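Remark on the chemistry: the structure is read as (2S,3S,5R), with 2-aryl and 3-methyl trans and the 5-allyl group on the same face as the 2-aryl group. Benzofuran numbering of the target (O1, C2, C3, C3a, C4–C7, C7a) is used for the corresponding atoms of all intermediates.

## The problem

The target 25 is a 2,3-dihydrobenzofuran-6(5H)-one. Ring B (O1, C2, C3, C3a, C7a) is a dihydrofuran; ring A is not aromatic but a linearly conjugated cyclohexa-2,4-dienone (C6=O, C7=C7a, C3a=C4) that ends in the quaternary C5 bearing methoxy and allyl. Ring A is oxygenated at C5, C6, C7 and C7a, so it must either be built at the dienone oxidation level or be reached by a dearomatisation that has to find C5 among several activated positions. Of the three stereocentres, C2 (aryl) and C3 (methyl) are adjacent and trans, so one can set the other. C5 is separated from C3 by the sp2 carbons C3a and C4 and can feel the existing centres only weakly. The dienone is the fragile part: two enol ethers, a benzylic ether at C2 next to an electron-rich arene, and an allyl group on a dienone carbon that can migrate in acid or on heating, so the endgame must be neutral and cool. The enabling feature is that C6(=O)–C7(OMe)=C7a–C3a=C4–C5 is exactly what a dienylketene gives on 6π ring closure. C6=O next to C7–OMe is what CO insertion into a chromium methoxycarbene delivers, and C5 carries no hydrogen, so the closure must stop at the dienone.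

## Retrosynthesis

**Ring A (C5–C6 and C6–C7).** Target 25 is opened at both bonds to C6, leaving the chromium methoxycarbene 23, with C6 as one of its CO ligands. Cutting only C5–C6 or only C4–C5 would leave a 1,2-dioxygenated chain to be assembled and oxidised separately; here the metal supplies C6, joins it to both neighbours and gives the dienone oxidation level directly. The precursor has no ring A and no C5 stereocentre. The forward step must insert CO, close a 6π system across the ring-fixed C7a=C3a bond and choose a face at C5.

**Carbene (C7–C7a).** Complex 23 is cut between C7 and C7a: C7 and its oxygen come from Cr(CO)6 (20), the O-methyl from MeOTf, and C7a must be a vinyl anion. Stannane 19 is preferred to the C7a–H compound because the side chain holds a doubly allylic CH2 and C2–H is benzylic and α to oxygen; tin–lithium exchange at −78 °C should outpace both deprotonations. The forward step needs clean exchange, capture by Cr(CO)6 and O-methylation of the acylchromate.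

**Enol ether (C4=C5).** Stannane 19 is cut at the C4=C5 double bond into aldehyde 12 and the α-methoxy phosphine oxide 16, which comes from 13 and allyl bromide 14. A Horner–Wittig reaction is chosen over an α-methoxy ylide for three reasons: the phosphinoyl carbanion is the better nucleophile toward a hindered vinylogous formate; the alkoxide adducts 18 eliminate by a defined syn pathway; and the same reagents allow a two-stage, stereospecific variant if needed. The olefination is run in one flask, because a stage that isolates the adducts would hand on two useful diastereomers side by side. The forward step must give the Z geometry, on which the configuration at C5 depends, or at least allow the E isomer to be removed.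

**Tin at C7a.** Aldehyde 12 goes back to the tin-free aldehyde 8; no skeletal bond is cut. The tin must be in place before the allyl group arrives, since the strong base needed for C7a–H would not spare the skipped diene. The formyl group is reduced to alcohol 9, whose alkoxide directs lithiation to C7a; stannylation gives 11 and re-oxidation gives 12. This costs two redox steps and buys a site-selective metalation.

**C3a–C4.** Aldehyde 8 is cut at the formyl carbon to enol ether 6. Electrophilic formylation at the β-carbon of the enol ether is the natural forward reaction and needs no prior functionalisation of C3a.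

**Ring B (O1–C7a).** Dihydrofuran 6 is opened to the homopropargylic alcohol 5. Cycloisomerisation of a terminal alkynol is atom-neutral and touches neither stereocentre; a lactone reduction–dehydration sequence to the same enol ether would be several steps longer.

**C2–C3.** Alkynol 5 is cut between the two stereocentres into 3,4,5-trimethoxybenzaldehyde 3 and the mesylate 2 of (R)-but-3-yn-2-ol 1. One allenylmetal addition must set both centres, C3 from the reagent and C2 by anti selectivity.

## Roads not taken

**Alternative 1:** The cut is the C3–C3a bond, traced back to the C4–C4a bond of a 2-aryl-2H-chromene A1. In the forward step PhI(OH)OTs (trivalent iodine) in methanol adds to C3, the ring A carbon migrates from C4 to C3, the pyran contracts to ring B and the expelled carbon appears as the dimethyl acetal of A2.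
- Merits: the trans C2/C3 relation follows from the anti migration, ring A stays aromatic and robust, and no organometallic photochemistry is needed. In robustness of the individual steps this road is better than the chosen one.
- Weak points: the acetal must be degraded to a methyl group over about three steps, the allyl group must be brought to C5, and ring A must be dearomatised last by oxidative methanol addition. For a phenol flanked by 5-allyl and 7-methoxy, addition at the methoxy-bearing C7 is the normal course, and addition at C5 would have no facial bias.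
- Comparison: the chosen plan is shorter, has no regiochemical question because C6 can only bond to C5, and can recycle the wrong C5 epimer.

**Alternative 2:** The cuts are C3–CH3 and C3a–C4, with ring A still open. Me2CuLi (monovalent copper) adds methyl to butenolide A3 anti to the aryl group; the enolate is silylated and adds to the α-quaternary aldehyde A4 under BF3·OEt2 to give lactone A5.
- Merits: convergent, reliable trans control at C3, and C5 arrives as a preformed stereocentre of defined configuration. In control of C5 this road is clearly better than the chosen one.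
- Weak points: A4 needs its own enantioselective synthesis and is an α-alkoxy β-keto aldehyde prone to cleavage. The aldol at a neopentyl aldehyde is hindered. After coupling, ring A must still be closed by attack of the C7 enolate on the lactone carbonyl, the opened lactone re-closed as the enol ether, and the C4 carbinol dehydrated.
- Comparison: the chosen plan closes ring A in one step at the right oxidation level and offsets its weak C5 control by epimer recycling.

**Alternative 3:** The cut is O1–C2: ring B is closed last from the spirocyclopropane A6, in which ring A is a saturated 2-methoxy-1,3-dione already carrying C5. Sc(OTf)3 opens the C3a–C2 bond and the C7a enolate oxygen closes on the benzylic C2 to give A7.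
- Merits: C5 can be set early on a simple ring by an enantioselective allylation, again better than the chosen plan at C5, and the ring expansion should settle on the trans ring B.
- Weak points: A6 has several stereocentres including a spiro quaternary carbon, the benzylic cation erases C2, and A7 lacks the C3a=C4 double bond, so a late dehydrogenation next to the quaternary C5 is needed in the presence of the allyl group.
- Comparison: the chosen plan needs no late oxidation-state change and fewer steps.

Key step: step 11

## Route

Step 1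
Reactants: 1 (R)-but-3-yn-2-ol
Product: 2 (R)-but-3-yn-2-yl methanesulfonate
Conditions: MsCl, Et3N, CH2Cl2, −78 → 0 °C
Reagents that add atoms: methanesulfonyl chloride, CS(=O)(=O)Cl
Why: O-sulfonylation of a secondary propargylic alcohol; the C–O bond is not touched, so the R configuration is kept.

Step 2
Reactants: 2 (R)-but-3-yn-2-yl methanesulfonate; 3 3,4,5-trimethoxybenzaldehyde
Product: 5 (1S,2S)-2-methyl-1-(3,4,5-trimethoxyphenyl)but-3-yn-1-ol, via allenylzinc reagent 4 (not isolated)
Conditions: Pd(OAc)2 (5 mol %), PPh3 (5 mol %), Et2Zn (3 equiv), THF, −78 → −20 °C; aq. NH4Cl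
Reagents that add atoms: none
Why: Marshall propargylation: zerovalent palladium opens the mesylate anti (SN2′), Et2Zn transmetalates to the (P)-allenylzinc 4, and this adds to the aldehyde through a cyclic SE2′ transition state. The allene axis sets the methyl-bearing carbon as S, and placing the aryl group anti to the allenyl methyl should favour the anti (1S,2S) adduct; the syn isomer would be removed by chromatography.

Step 3
Reactants: 5 (1S,2S)-2-methyl-1-(3,4,5-trimethoxyphenyl)but-3-yn-1-ol
Product: 6 (2S,3S)-3-methyl-2-(3,4,5-trimethoxyphenyl)-2,3-dihydrofuran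
Conditions: Mo(CO)6 (25 mol %), Et3N, Et2O, hν (350 nm) to form Et3N·Mo(CO)5, then 5, 20 °C
Reagents that add atoms: none
Why: Alkynol cycloisomerisation through a molybdenum vinylidene: 1,2-hydrogen shift, attack of the hydroxyl on the vinylidene carbon and protodemetalation give the endocyclic enol ether, as known for 1-arylbut-3-yn-1-ols. Neither stereocentre takes part.

Step 4
Reactants: 6 (2S,3S)-3-methyl-2-(3,4,5-trimethoxyphenyl)-2,3-dihydrofuran
Product: 8 (4S,5S)-4-methyl-5-(3,4,5-trimethoxyphenyl)-4,5-dihydrofuran-3-carbaldehyde, via iminium chloride 7 (not isolated)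
Conditions: POCl3, DMF, CH2Cl2, 0 → 20 °C; aq. NaOAc
Reagents that add atoms: N,N-dimethylformamide, CN(C)C=O; water, O
Why: Vilsmeier–Haack formylation at the β-carbon of a cyclic enol ether, as for dihydropyrans and glycals; the enol ether is far more nucleophilic than the trimethoxyphenyl ring at this temperature. Buffered hydrolysis of 7 gives the vinylogous formate, and C3 cannot enolise into the new carbonyl.

Step 5
Reactants: 8 (4S,5S)-4-methyl-5-(3,4,5-trimethoxyphenyl)-4,5-dihydrofuran-3-carbaldehyde
Product: 9 [(4S,5S)-4-methyl-5-(3,4,5-trimethoxyphenyl)-4,5-dihydrofuran-3-yl]methanol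
Conditions: NaBH4, EtOH–THF, 0 °C; aq. NaHCO3
Reagents that add atoms: none
Why: 1,2-Reduction of a β-alkoxy enal by borohydride; the basic medium and work-up protect the acid-labile allylic alcohol.

Step 6
Reactants: 9 [(4S,5S)-4-methyl-5-(3,4,5-trimethoxyphenyl)-4,5-dihydrofuran-3-yl]methanol
Product: 11 [(4S,5S)-4-methyl-2-(tributylstannyl)-5-(3,4,5-trimethoxyphenyl)-4,5-dihydrofuran-3-yl]methanol, via dilithio alkoxide 10 (not isolated)
Conditions: t-BuLi (2.3 equiv), THF, −78 → −20 °C; Bu3SnCl (1.1 equiv), −78 → 20 °C; aq. NaHCO3
Reagents that add atoms: tributyltin chloride, CCCC[Sn](Cl)(CCCC)CCCC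
Why: Alkoxide-directed α-lithiation of a cyclic enol ether, the counterpart of the C2 lithiation of 3-furylmethanol and of the α-lithiation of dihydrofurans, followed by C-stannylation. The lithium alkoxide holds the base next to C7a–H, away from the benzylic C2–H.

Step 7
Reactants: 11 [(4S,5S)-4-methyl-2-(tributylstannyl)-5-(3,4,5-trimethoxyphenyl)-4,5-dihydrofuran-3-yl]methanol
Product: 12 (4S,5S)-4-methyl-2-(tributylstannyl)-5-(3,4,5-trimethoxyphenyl)-4,5-dihydrofuran-3-carbaldehyde
Conditions: activated MnO2 (excess), CH2Cl2, 20 °C
Reagents that add atoms: none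
Why: Oxidation of an allylic alcohol by MnO2 under neutral conditions, which an α-stannyl enol ether should tolerate.

Step 8
Reactants: 13 (methoxymethyl)diphenylphosphine oxide; 14 allyl bromide
Product: 16 (1-methoxybut-3-en-1-yl)diphenylphosphine oxide (racemic), via lithiated phosphine oxide 15 (not isolated)
Conditions: LDA, THF, −78 °C; 14, −78 → 0 °C
Reagents that add atoms: none
Why: α-Alkylation of a phosphine-oxide-stabilised, α-alkoxy carbanion with a reactive allylic bromide.

Step 9
Reactants: 12 (4S,5S)-4-methyl-2-(tributylstannyl)-5-(3,4,5-trimethoxyphenyl)-4,5-dihydrofuran-3-carbaldehyde; 16 (1-methoxybut-3-en-1-yl)diphenylphosphine oxide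
Product: 19 tributyl{(4S,5S)-3-[(1Z)-2-methoxypenta-1,4-dien-1-yl]-4-methyl-5-(3,4,5-trimethoxyphenyl)-4,5-dihydrofuran-2-yl}stannane, via lithiated phosphine oxide 17 (not isolated), via lithium alkoxide adducts 18 (not isolated)
Conditions: 16, LDA, THF, −78 °C; 12, −78 °C; KOtBu, −78 → 40 °C; chromatography on Et3N-deactivated silica
Reagents that add atoms: none
Why: One-flask Horner–Wittig olefination: the carbanion 17 adds to the aldehyde, and exchange of lithium for potassium lets the alkoxides 18 lose diphenylphosphinate by syn elimination, the like adducts giving the Z and the unlike adducts the E enol ether. Potassium alkoxides of such stabilised, fully substituted carbanions can revert to 12 and 17, so the ratio should be set largely by the elimination rates; the like alkoxides eclipse the ring with methoxy and not with the allyl CH2 and should eliminate faster. The E isomer would be removed by chromatography.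

Step 10
Reactants: 19 tributyl{(4S,5S)-3-[(1Z)-2-methoxypenta-1,4-dien-1-yl]-4-methyl-5-(3,4,5-trimethoxyphenyl)-4,5-dihydrofuran-2-yl}stannane; 20 hexacarbonylchromium Cr(CO)6
Product: 23 pentacarbonyl{methoxy[(4S,5S)-3-((1Z)-2-methoxypenta-1,4-dien-1-yl)-4-methyl-5-(3,4,5-trimethoxyphenyl)-4,5-dihydrofuran-2-yl]methylidene}chromium, via vinyllithium 21 (not isolated), via lithium acylchromate 22 (not isolated)
Conditions: n-BuLi (1.05 equiv), THF, −78 °C; Cr(CO)6, THF, −78 → 0 °C; evaporate; MeOTf, CH2Cl2, 0 °C
Reagents that add atoms: methyl trifluoromethanesulfonate, COS(=O)(=O)C(F)(F)F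
Why: Fischer carbene synthesis: tin–lithium exchange of an α-alkoxyvinyl stannane, addition of the vinyllithium to a CO ligand of zerovalent chromium, and O-methylation of the acylchromate, as known for α-lithiated cyclic enol ethers. In the Z enol ether the doubly allylic CH2 lies trans to the ring and out of reach of C7a–Li, so only the slower intermolecular proton transfer can compete with exchange and capture at −78 °C.

Step 11
Reactants: 23 pentacarbonyl{methoxy[(4S,5S)-3-((1Z)-2-methoxypenta-1,4-dien-1-yl)-4-methyl-5-(3,4,5-trimethoxyphenyl)-4,5-dihydrofuran-2-yl]methylidene}chromium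
Product: 25 (2S,3S,5R)-5,7-dimethoxy-3-methyl-5-(prop-2-en-1-yl)-2-(3,4,5-trimethoxyphenyl)-2,3-dihydro-1-benzofuran-6(5H)-one, via chromium-bound dienylketene 24 (not isolated)
Conditions: hν (blue LEDs, 450 nm), CO (1 atm), degassed THF, 15–20 °C
Reagents that add atoms: none
Why: Visible-light excitation of the charge-transfer band of 23 inserts a cis CO ligand into the Cr=C7 bond and gives the chromium-bound dienylketene 24 (C6–C7 formed); the CO atmosphere suppresses CO loss and returns the metal as Cr(CO)6. The ketene carbon C6 then bonds to C5 in a thermal, disrotatory 6π-electrocyclisation across the ring-fixed C7a=C3a bond, which closes the six-membered ring A. The closest known reactions are the photochemical benzannulation of dienyl chromium alkoxycarbenes to ortho-alkoxyphenols and the closure of dienylketenes with a disubstituted terminus to cyclohexa-2,4-dienones. Because C5 has no hydrogen the dienone cannot tautomerise and is the product, with the CO ligand as C6=O and the carbene methoxy as 7-OMe. At C5 the Z enol ether places methoxy inside and allyl outside, and disrotation turns the inside group to the face away from the incoming C6. Closure through the helix in which H-4 tilts toward H-3 and not toward the C3 methyl puts allyl on the aryl face, which is 5R. This bias rests on the C3 methyl alone, so only modest selectivity is expected; the 5-epimer is separated and re-irradiated, since photochemical ring opening of the dienone regenerates the dienylketene and lets it close again. The step also needs the electrocyclisation to outrun ketene [2+2] addition to the enol ether or allyl group and thermal closure of the carbene to a cyclopentadiene, which the locked s-cis geometry and the low temperature should secure.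

## Compound list

1 | (R)-but-3-yn-2-ol | C#C[C@@H](C)O | starting material
2 | (R)-but-3-yn-2-yl methanesulfonate | C#C[C@@H](C)OS(C)(=O)=O | intermediate
3 | 3,4,5-trimethoxybenzaldehyde | COc1cc(C=O)cc(OC)c1OC | starting material
4 | (P)-buta-1,2-dien-1-yl(ethyl)zinc | CC[Zn]C([H])=[C@@]=C([H])C | intermediate (not isolated)
5 | (1S,2S)-2-methyl-1-(3,4,5-trimethoxyphenyl)but-3-yn-1-ol | C#C[C@H](C)[C@H](O)c1cc(OC)c(OC)c(OC)c1 | intermediate
6 | (2S,3S)-3-methyl-2-(3,4,5-trimethoxyphenyl)-2,3-dihydrofuran | C1=C[C@H](C)[C@@H](c2cc(OC)c(OC)c(OC)c2)O1 | intermediate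
7 | N-{[(4S,5S)-4-methyl-5-(3,4,5-trimethoxyphenyl)-4,5-dihydrofuran-3-yl]methylidene}-N-methylmethanaminium chloride | C1=C(C=[N+](C)C)[C@H](C)[C@@H](c2cc(OC)c(OC)c(OC)c2)O1.[Cl-] | intermediate (not isolated)
8 | (4S,5S)-4-methyl-5-(3,4,5-trimethoxyphenyl)-4,5-dihydrofuran-3-carbaldehyde | C1=C(C=O)[C@H](C)[C@@H](c2cc(OC)c(OC)c(OC)c2)O1 | intermediate
9 | [(4S,5S)-4-methyl-5-(3,4,5-trimethoxyphenyl)-4,5-dihydrofuran-3-yl]methanol | C1=C(CO)[C@H](C)[C@@H](c2cc(OC)c(OC)c(OC)c2)O1 | intermediate
10 | lithium [(4S,5S)-2-lithio-4-methyl-5-(3,4,5-trimethoxyphenyl)-4,5-dihydrofuran-3-yl]methanolate | [Li]C1=C(CO[Li])[C@H](C)[C@@H](c2cc(OC)c(OC)c(OC)c2)O1 | intermediate (not isolated)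
11 | [(4S,5S)-4-methyl-2-(tributylstannyl)-5-(3,4,5-trimethoxyphenyl)-4,5-dihydrofuran-3-yl]methanol | CCCC[Sn](CCCC)(CCCC)C1=C(CO)[C@H](C)[C@@H](c2cc(OC)c(OC)c(OC)c2)O1 | intermediate
12 | (4S,5S)-4-methyl-2-(tributylstannyl)-5-(3,4,5-trimethoxyphenyl)-4,5-dihydrofuran-3-carbaldehyde | CCCC[Sn](CCCC)(CCCC)C1=C(C=O)[C@H](C)[C@@H](c2cc(OC)c(OC)c(OC)c2)O1 | intermediate
13 | (methoxymethyl)diphenylphosphine oxide | COCP(=O)(c1ccccc1)c1ccccc1 | starting material
14 | allyl bromide | C=CCBr | starting material
15 | [lithio(methoxy)methyl]diphenylphosphine oxide | [Li]C(OC)P(=O)(c1ccccc1)c1ccccc1 | intermediate (not isolated)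
16 | (1-methoxybut-3-en-1-yl)diphenylphosphine oxide (racemic) | COC(CC=C)P(=O)(c1ccccc1)c1ccccc1 | intermediate
17 | (1-lithio-1-methoxybut-3-en-1-yl)diphenylphosphine oxide | [Li]C(OC)(CC=C)P(=O)(c1ccccc1)c1ccccc1 | intermediate (not isolated)
18 | lithium 2-(diphenylphosphoryl)-2-methoxy-1-[(4S,5S)-4-methyl-2-(tributylstannyl)-5-(3,4,5-trimethoxyphenyl)-4,5-dihydrofuran-3-yl]pent-4-en-1-olate (all four side-chain diastereomers) | CCCC[Sn](CCCC)(CCCC)C1=C(C([O-])C(OC)(CC=C)P(=O)(c2ccccc2)c2ccccc2)[C@H](C)[C@@H](c2cc(OC)c(OC)c(OC)c2)O1.[Li+] | intermediate (not isolated)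
19 | tributyl{(4S,5S)-3-[(1Z)-2-methoxypenta-1,4-dien-1-yl]-4-methyl-5-(3,4,5-trimethoxyphenyl)-4,5-dihydrofuran-2-yl}stannane | CCCC[Sn](CCCC)(CCCC)C1=C(/C=C(\OC)CC=C)[C@H](C)[C@@H](c2cc(OC)c(OC)c(OC)c2)O1 | intermediate
20 | hexacarbonylchromium, Cr(CO)6 | O=C=[Cr](=C=O)(=C=O)(=C=O)(=C=O)=C=O | starting material
21 | {(4S,5S)-3-[(1Z)-2-methoxypenta-1,4-dien-1-yl]-4-methyl-5-(3,4,5-trimethoxyphenyl)-4,5-dihydrofuran-2-yl}lithium | [Li]C1=C(/C=C(\OC)CC=C)[C@H](C)[C@@H](c2cc(OC)c(OC)c(OC)c2)O1 | intermediate (not isolated)
22 | lithium pentacarbonyl[{(4S,5S)-3-[(1Z)-2-methoxypenta-1,4-dien-1-yl]-4-methyl-5-(3,4,5-trimethoxyphenyl)-4,5-dihydrofuran-2-yl}(oxido)methylidene]chromium | [Li+].[O-]C(=[Cr](=C=O)(=C=O)(=C=O)(=C=O)=C=O)C1=C(/C=C(\OC)CC=C)[C@H](C)[C@@H](c2cc(OC)c(OC)c(OC)c2)O1 | intermediate (not isolated)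
23 | pentacarbonyl{methoxy[(4S,5S)-3-((1Z)-2-methoxypenta-1,4-dien-1-yl)-4-methyl-5-(3,4,5-trimethoxyphenyl)-4,5-dihydrofuran-2-yl]methylidene}chromium | COC(=[Cr](=C=O)(=C=O)(=C=O)(=C=O)=C=O)C1=C(/C=C(\OC)CC=C)[C@H](C)[C@@H](c2cc(OC)c(OC)c(OC)c2)O1 | intermediate
24 | 2-methoxy-2-{(4S,5S)-3-[(1Z)-2-methoxypenta-1,4-dien-1-yl]-4-methyl-5-(3,4,5-trimethoxyphenyl)-4,5-dihydrofuran-2-yl}ethen-1-one (dienylketene, formed on chromium) | O=C=C(OC)C1=C(/C=C(\OC)CC=C)[C@H](C)[C@@H](c2cc(OC)c(OC)c(OC)c2)O1 | intermediate (not isolated)
25 | (2S,3S,5R)-5,7-dimethoxy-3-methyl-5-(prop-2-en-1-yl)-2-(3,4,5-trimethoxyphenyl)-2,3-dihydro-1-benzofuran-6(5H)-one | C=CC[C@@]1(OC)C=C2C(=C(OC)C1=O)O[C@H](c1cc(OC)c(OC)c(OC)c1)[C@H]2C | target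

## Step count and least certain steps

Total step count: 11. Longest linear sequence: 10 steps (steps 1–7 and 9–11, from 1); step 8 prepares the olefination reagent.

**Step 11 (key step).** The most likely failures are poor facial selectivity at C5, because only the C3 methyl distinguishes the two helical closures, and diversion of the excited carbene into CO loss, loss of the carbene ligand or thermal five-ring closure before CO insertion. Fallback, from 23 back to 25 without light: 23 is treated with tert-butyl isocyanide in THF at 25–50 °C in the dark. Isocyanide insertion into the Cr=C7 bond gives the ketenimine F1, which closes by the same 6π-electrocyclisation to the N-tert-butyl dienimine F2; mild hydrolysis (aqueous oxalic acid on silica) then gives 25.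

**Step 9.** The most likely failure is poor Z selectivity: the addition of 17 to the aldehyde is not expected to be diastereoselective, and reversal of the adducts before elimination may be incomplete, so the geometry would not be corrected and the isomers may be hard to separate. Fallback, from 12 (with 16) back to 19, is the two-stage, stereospecific form of the reaction. The lithium alkoxides are quenched with aq. NH4Cl at −78 °C and the β-hydroxy phosphine oxides are isolated. The like pair, the (1R,2R) adduct F3 and the (1S,2S) adduct F4, is separated from the unlike pair on Et3N-deactivated silica. KH in THF (0 → 20 °C) then brings about syn elimination from both like adducts, which can give only the Z enol ether 19.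

**Step 10.** The most likely failure is quenching of vinyllithium 21 by intermolecular proton transfer from the doubly allylic CH2 while the sparingly soluble Cr(CO)6 is taken up slowly. Fallback, from 12 (with 16) back to 23: the chromium is introduced before the skipped diene exists. The like adducts F3 and F4, obtained as in the fallback for step 9, are treated with n-BuLi (2.1 equiv, THF, −78 °C; alkoxide formation, then tin–lithium exchange) and Cr(CO)6 to give the dilithium acylchromate alkoxides F5 (from F3) and F6 (from F4). KOtBu then triggers the Horner–Wittig elimination on the base-stable acylchromate to give the potassium acylchromate F7, and MeOTf in CH2Cl2 gives 23.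

**Step 6.** The most likely failure is competing deprotonation by t-BuLi at the benzylic C2–H next to the ring oxygen or on the arene, followed by ring fragmentation. Fallback, from 8 back to 12, which also removes steps 5 and 7: aldehyde 8 is zincated at C7a with TMP2Zn·2MgCl2·2LiCl (THF, 20 °C), a base that tolerates the formyl group and reaches only the C–H activated by both the ring oxygen and the carbonyl. Iodine gives the iodo aldehyde F8, and stannylation with Bu3SnSnBu3 and Pd(PPh3)4 (toluene, 80 °C) gives 12.

## Further compounds

F1 | step 11 | N-tert-butyl-2-methoxy-2-{(4S,5S)-3-[(1Z)-2-methoxypenta-1,4-dien-1-yl]-4-methyl-5-(3,4,5-trimethoxyphenyl)-4,5-dihydrofuran-2-yl}ethen-1-imine (ketenimine) | CC(C)(C)N=C=C(OC)C1=C(/C=C(\OC)CC=C)[C@H](C)[C@@H](c2cc(OC)c(OC)c(OC)c2)O1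
F2 | step 11 | (2S,3S,5R)-N-tert-butyl-5,7-dimethoxy-3-methyl-5-(prop-2-en-1-yl)-2-(3,4,5-trimethoxyphenyl)-2,3-dihydro-1-benzofuran-6(5H)-imine | C=CC[C@@]1(OC)C=C2C(=C(OC)C1=NC(C)(C)C)O[C@H](c1cc(OC)c(OC)c(OC)c1)[C@H]2C
F3 | step 9 | (1R,2R)-2-(diphenylphosphoryl)-2-methoxy-1-[(4S,5S)-4-methyl-2-(tributylstannyl)-5-(3,4,5-trimethoxyphenyl)-4,5-dihydrofuran-3-yl]pent-4-en-1-ol | CCCC[Sn](CCCC)(CCCC)C1=C([C@@H](O)[C@@](OC)(CC=C)P(=O)(c2ccccc2)c2ccccc2)[C@H](C)[C@@H](c2cc(OC)c(OC)c(OC)c2)O1
F4 | step 9 | (1S,2S)-2-(diphenylphosphoryl)-2-methoxy-1-[(4S,5S)-4-methyl-2-(tributylstannyl)-5-(3,4,5-trimethoxyphenyl)-4,5-dihydrofuran-3-yl]pent-4-en-1-ol | CCCC[Sn](CCCC)(CCCC)C1=C([C@H](O)[C@](OC)(CC=C)P(=O)(c2ccccc2)c2ccccc2)[C@H](C)[C@@H](c2cc(OC)c(OC)c(OC)c2)O1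
F5 | step 10 | dilithium pentacarbonyl[{(4S,5S)-3-[(1R,2R)-2-(diphenylphosphoryl)-2-methoxy-1-oxidopent-4-en-1-yl]-4-methyl-5-(3,4,5-trimethoxyphenyl)-4,5-dihydrofuran-2-yl}(oxido)methylidene]chromium | [Li+].[Li+].[O-]C(=[Cr](=C=O)(=C=O)(=C=O)(=C=O)=C=O)C1=C([C@@H]([O-])[C@@](OC)(CC=C)P(=O)(c2ccccc2)c2ccccc2)[C@H](C)[C@@H](c2cc(OC)c(OC)c(OC)c2)O1
F6 | step 10 | dilithium pentacarbonyl[{(4S,5S)-3-[(1S,2S)-2-(diphenylphosphoryl)-2-methoxy-1-oxidopent-4-en-1-yl]-4-methyl-5-(3,4,5-trimethoxyphenyl)-4,5-dihydrofuran-2-yl}(oxido)methylidene]chromium | [Li+].[Li+].[O-]C(=[Cr](=C=O)(=C=O)(=C=O)(=C=O)=C=O)C1=C([C@H]([O-])[C@](OC)(CC=C)P(=O)(c2ccccc2)c2ccccc2)[C@H](C)[C@@H](c2cc(OC)c(OC)c(OC)c2)O1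
F7 | step 10 | potassium pentacarbonyl[{(4S,5S)-3-[(1Z)-2-methoxypenta-1,4-dien-1-yl]-4-methyl-5-(3,4,5-trimethoxyphenyl)-4,5-dihydrofuran-2-yl}(oxido)methylidene]chromium | [K+].[O-]C(=[Cr](=C=O)(=C=O)(=C=O)(=C=O)=C=O)C1=C(/C=C(\OC)CC=C)[C@H](C)[C@@H](c2cc(OC)c(OC)c(OC)c2)O1
F8 | step 6 | (4S,5S)-2-iodo-4-methyl-5-(3,4,5-trimethoxyphenyl)-4,5-dihydrofuran-3-carbaldehyde | IC1=C(C=O)[C@H](C)[C@@H](c2cc(OC)c(OC)c(OC)c2)O1
A1 | alternative 1 | (2S)-8-methoxy-7-(methoxymethoxy)-2-(3,4,5-trimethoxyphenyl)-2H-chromene | COCOc1ccc2C=C[C@@H](c3cc(OC)c(OC)c(OC)c3)Oc2c1OC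
A2 | alternative 1 | (2S,3S)-3-(dimethoxymethyl)-7-methoxy-6-(methoxymethoxy)-2-(3,4,5-trimethoxyphenyl)-2,3-dihydro-1-benzofuran | COCOc1ccc2c(c1OC)O[C@H](c1cc(OC)c(OC)c(OC)c1)[C@H]2C(OC)OC
A3 | alternative 2 | (5S)-5-(3,4,5-trimethoxyphenyl)furan-2(5H)-one | O=C1C=C[C@@H](c2cc(OC)c(OC)c(OC)c2)O1
A4 | alternative 2 | (2R)-2-methoxy-2-(methoxyacetyl)pent-4-enal | C=CC[C@@](C(=O)COC)(OC)C=O
A5 | alternative 2 | (3R,4S,5S)-3-[(2R)-1-hydroxy-2-methoxy-2-(methoxyacetyl)pent-4-en-1-yl]-4-methyl-5-(3,4,5-trimethoxyphenyl)oxolan-2-one (carbinol epimers) | C=CC[C@@](C(=O)COC)(OC)C(O)[C@@H]1C(=O)O[C@H](c2cc(OC)c(OC)c(OC)c2)[C@H]1C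
A6 | alternative 3 | (7R)-5,7-dimethoxy-2-methyl-7-(prop-2-en-1-yl)-1-(3,4,5-trimethoxyphenyl)spiro[2.5]octane-4,6-dione (trans aryl/methyl on the three-membered ring, other centres left open) | C=CC[C@@]1(OC)CC2(C(=O)C(OC)C1=O)C(c1cc(OC)c(OC)c(OC)c1)C2C
A7 | alternative 3 | (2S,3S,3aS,5R)-5,7-dimethoxy-3-methyl-5-(prop-2-en-1-yl)-2-(3,4,5-trimethoxyphenyl)-2,3,3a,4-tetrahydro-1-benzofuran-6(5H)-one | C=CC[C@@]1(OC)C[C@@H]2C(=C(OC)C1=O)O[C@H](c1cc(OC)c(OC)c(OC)c1)[C@H]2C
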